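**Retrosynthetic overview**

1. Locants: ring A is the 4,5-dihydroxy-7-methyl-1-tetralone unit (C1 ketone, C2, C3, C4 carbinol, C4a, C5 phenol carbon, C8a); ring B is the 4,8-dihydroxy-6-methyl-1-tetralone unit (primed locants), bonded through C7' to C3. Target 27 comes from 26 by removal of three silyl groups.
2. 26 is cut at C2–C3 and C4–C4a of the ring A carbocycle. Both bonds are made in one flask from phenacyl bromide 8 (ring A arene, iodine on C4a) and arylacetaldehyde 24 (ring B): catalytic asymmetric enamine α-alkylation, then aryl-chromium addition to the aldehyde.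
3. Enabling feature: C2 is α to the C1 aryl ketone (a phenacyl radical site), C4 is a benzylic carbinol bonded to aromatic C4a, and C3 carries the ring B aryl group. C3–C4 is therefore an arylacetaldehyde unit whose α-carbon takes up C2 and whose carbonyl carbon takes up C4a.
4. 8 comes from 3-methoxy-5-methylbenzoic acid (carboxylate/methoxy-directed lithiation puts iodine on C4a). 24 comes from allyl phenol 21, made by Diels–Alder/aromatization of (R)-2-bromo-4-silyloxycyclohexenone 14 (C4' from a CBS reduction) with the allyl-bearing vinylketene acetal 19.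
5. Ring order: ring B carbocycle (bought as cyclohexenone 9), ring B arene (step 13), ring A carbocycle (step 16); the ring A arene is bought.

Key step: step 16

Assumption: compounds 1, 9 and 15 are taken as catalogue chemicals.

**Route**

Step 1
Reactants: 1 3-methoxy-5-methylbenzoic acid
Product: 3 2-iodo-3-methoxy-5-methylbenzoic acid, via dilithiated benzoate 2 (not isolated)
Conditions: LiTMP (excess), THF, 0 °C; then I2, −78 °C to rt; aq. HCl
Reagents that add atoms: iodine, II
Why: Directed ortho-metalation: the lithium carboxylate and the methoxy group together acidify the C–H between them, so the amide base removes that proton and iodine traps the aryllithium at the future C4a.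

Step 2
Reactants: 3 2-iodo-3-methoxy-5-methylbenzoic acid
Product: 4 2-iodo-N,3-dimethoxy-N,5-dimethylbenzamide
Conditions: MeNH(OMe)·HCl, EDC·HCl, 1-hydroxybenzotriazole (cat.), iPr2NEt, CH2Cl2, rt
Reagents that add atoms: N,O-dimethylhydroxylamine hydrochloride, CNOC.Cl
Why: Carbodiimide amide coupling should give the Weinreb amide, which allows clean conversion to the methyl ketone.

Step 3
Reactants: 4 2-iodo-N,3-dimethoxy-N,5-dimethylbenzamide
Product: 5 1-(2-iodo-3-methoxy-5-methylphenyl)ethan-1-one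
Conditions: MeMgBr, THF, 0 °C; aq. NH4Cl
Reagents that add atoms: methylmagnesium bromide, C[Mg]Br
Why: Weinreb ketone synthesis: the chelated tetrahedral adduct prevents over-addition, and MeMgBr should not exchange with the aryl iodide at this temperature.

Step 4
Reactants: 5 1-(2-iodo-3-methoxy-5-methylphenyl)ethan-1-one
Product: 6 1-(3-hydroxy-2-iodo-5-methylphenyl)ethan-1-one
Conditions: BBr3, CH2Cl2, −78 to 0 °C; H2O
Reagents that add atoms: none
Why: Lewis-acid cleavage of an aryl methyl ether, placed early so that no acid-sensitive carbinol is present.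

Step 5
Reactants: 6 1-(3-hydroxy-2-iodo-5-methylphenyl)ethan-1-one
Product: 7 1-[2-iodo-5-methyl-3-(triisopropylsilyloxy)phenyl]ethan-1-one
Conditions: TIPSCl, imidazole, DMF, 40 °C
Reagents that add atoms: chlorotri(propan-2-yl)silane, CC(C)[Si](Cl)(C(C)C)C(C)C
Why: Phenol silylation; the bulky, non-coordinating TIPS ether is needed in step 16 to steer the ring closure and should tolerate the bromination and the chromium reagent.

Step 6
Reactants: 7 1-[2-iodo-5-methyl-3-(triisopropylsilyloxy)phenyl]ethan-1-one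
Product: 8 2-bromo-1-[2-iodo-5-methyl-3-(triisopropylsilyloxy)phenyl]ethan-1-one
Conditions: CuBr2, EtOAc/CHCl3, reflux
Reagents that add atoms: copper dibromide, Br[Cu]Br
Why: Selective α-monobromination of an aryl methyl ketone by CuBr2 through the enol, with only one enolizable position available.

Step 7
Reactants: 9 1,4-dioxaspiro[4.5]dec-6-en-8-one
Product: 10 (8R)-1,4-dioxaspiro[4.5]dec-6-en-8-ol
Conditions: (S)-1-methyl-3,3-diphenyltetrahydro-1H,3H-pyrrolo[1,2-c][1,3,2]oxazaborole (cat.), BH3·SMe2, THF, −30 °C; MeOH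
Reagents that add atoms: none
Why: Corey–Bakshi–Shibata reduction: with the alkenyl carbon as the large group, the (S)-oxazaborolidine should deliver hydride to the face that gives the R alcohol, which becomes C4' of ring B.

Step 8
Reactants: 10 (8R)-1,4-dioxaspiro[4.5]dec-6-en-8-ol
Product: 11 (8R)-8-(tert-butyldimethylsilyloxy)-1,4-dioxaspiro[4.5]dec-6-ene
Conditions: TBSCl, imidazole, DMF, rt
Reagents that add atoms: tert-butyl(chloro)dimethylsilane, CC(C)(C)[Si](C)(C)Cl
Why: Standard silylation of the allylic alcohol, which fixes the carbinol before the ketone is unmasked.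

Step 9
Reactants: 11 (8R)-8-(tert-butyldimethylsilyloxy)-1,4-dioxaspiro[4.5]dec-6-ene
Product: 12 (4R)-4-(tert-butyldimethylsilyloxy)cyclohex-2-en-1-one
Conditions: pyridinium p-toluenesulfonate (cat.), THF/H2O, 45 °C
Reagents that add atoms: water, O
Why: Mild acid hydrolysis of the allylic ketal should release the enone without touching the silyl ether or the γ-stereocenter.

Step 10
Reactants: 12 (4R)-4-(tert-butyldimethylsilyloxy)cyclohex-2-en-1-one
Product: 14 (4R)-2-bromo-4-(tert-butyldimethylsilyloxy)cyclohex-2-en-1-one, via trans-dibromide 13 (not isolated)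
Conditions: Br2, CH2Cl2, 0 °C; then Et3N, 0 °C to rt
Reagents that add atoms: bromine, BrBr
Why: Bromine addition to the enone followed by amine-induced loss of HBr (addition–elimination) gives the 2-bromoenone, a dienophile that can aromatize after cycloaddition.

Step 11
Reactants: 15 methyl 3-methylbut-2-enoate
Product: 17 methyl 2-(prop-1-en-2-yl)pent-4-enoate (racemic), via lithium dienolate 16 (not isolated)
Conditions: LDA, THF/DMPU, −78 °C; then allyl bromide, −78 to 0 °C
Reagents that add atoms: allyl bromide, C=CCBr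
Why: Kinetic alkylation of the extended ester enolate occurs at the α-carbon and gives the deconjugated α-allyl ester.

Step 12
Reactants: 17 methyl 2-(prop-1-en-2-yl)pent-4-enoate
Product: 19 [1-methoxy-2-(prop-1-en-2-yl)penta-1,4-dien-1-yl]oxy-trimethylsilane (E/Z mixture), via lithium dienolate 18 (not isolated)
Conditions: LDA, THF, −78 °C; then TMSCl, −78 °C to rt; non-aqueous work-up
Reagents that add atoms: chlorotrimethylsilane, C[Si](C)(C)Cl
Why: Deprotonation at the doubly activated α-carbon and O-silylation give the 1-methoxy-1-silyloxy diene (vinylketene acetal formation).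

Step 13
Reactants: 14 (4R)-2-bromo-4-(tert-butyldimethylsilyloxy)cyclohex-2-en-1-one, 19 [1-methoxy-2-(prop-1-en-2-yl)penta-1,4-dien-1-yl]oxy-trimethylsilane
Product: 21 (4R)-4-(tert-butyldimethylsilyloxy)-8-hydroxy-6-methyl-7-(prop-2-en-1-yl)-3,4-dihydronaphthalen-1(2H)-one, via bromo ketal cycloadduct 20 (not isolated)
Conditions: toluene, 80 °C; then DBU, 0 °C to rt; then aq. HCl/THF, 0 °C
Reagents that add atoms: none
Why: Diels–Alder reaction of a vinylketene acetal with a 2-haloenone, then loss of HBr and of the silyl methyl ketal, builds the ring B arene: the nucleophilic CH2 terminus of the diene bonds to the enone β-carbon, which places the hydroxyl next to the ketone-bearing carbon and the allyl group between hydroxyl and methyl, while the C4' center is not involved.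

Step 14
Reactants: 21 (4R)-4-(tert-butyldimethylsilyloxy)-8-hydroxy-6-methyl-7-(prop-2-en-1-yl)-3,4-dihydronaphthalen-1(2H)-one
Product: 22 (4R)-4,8-bis(tert-butyldimethylsilyloxy)-6-methyl-7-(prop-2-en-1-yl)-3,4-dihydronaphthalen-1(2H)-one
Conditions: TBSOTf, 2,6-lutidine, CH2Cl2, 0 °C to rt
Reagents that add atoms: tert-butyldimethylsilyl trifluoromethanesulfonate, CC(C)(C)[Si](C)(C)OS(=O)(=O)C(F)(F)F
Why: The silyl triflate should silylate the hindered, hydrogen-bonded phenol; capping it prevents lactol formation with the aldehyde made next.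

Step 15
Reactants: 22 (4R)-4,8-bis(tert-butyldimethylsilyloxy)-6-methyl-7-(prop-2-en-1-yl)-3,4-dihydronaphthalen-1(2H)-one
Product: 24 2-[(5R)-1,5-bis(tert-butyldimethylsilyloxy)-3-methyl-8-oxo-5,6,7,8-tetrahydronaphthalen-2-yl]acetaldehyde, via ozonide 23 (not isolated)
Conditions: O3, CH2Cl2, −78 °C (Sudan red 7B end point); then PPh3, −78 °C to rt
Reagents that add atoms: ozone, [O-][O+]=O
Why: Ozonolysis of the terminal alkene with reductive work-up gives the arylacetaldehyde, and the dye end point spares the arene.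

Step 16
Reactants: 8 2-bromo-1-[2-iodo-5-methyl-3-(triisopropylsilyloxy)phenyl]ethan-1-one, 24 2-[(5R)-1,5-bis(tert-butyldimethylsilyloxy)-3-methyl-8-oxo-5,6,7,8-tetrahydronaphthalen-2-yl]acetaldehyde
Product: 26 (3R,4S)-3-[(5R)-1,5-bis(tert-butyldimethylsilyloxy)-3-methyl-8-oxo-5,6,7,8-tetrahydronaphthalen-2-yl]-4-hydroxy-7-methyl-5-(triisopropylsilyloxy)-3,4-dihydronaphthalen-1(2H)-one, via keto aldehyde 25 (not isolated)
Conditions: 24 (slight excess), Ru(bpy)3Cl2 (cat.), (2S,5R)-2-tert-butyl-3,5-dimethylimidazolidin-4-one·CF3SO3H (cat.), 2,6-lutidine, DMF, blue LEDs, 23 °C; then degas, CrCl2 (excess), NiCl2 (cat.), same flask, 23 °C; aq. work-up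
Reagents that add atoms: none
Why: Photoexcited Ru(bpy)3Cl2 reduces bromide 8 to the electrophilic phenacyl radical, which adds to C3 of the E-enamine formed from aldehyde 24 and the imidazolidinone; oxidation of the resulting α-amino radical and hydrolysis give keto aldehyde 25 (bond C2–C3), the known photoredox organocatalytic α-alkylation of aldehydes with phenacyl bromides. Because the α-aryl aldehyde would lose its C3 configuration on isolation, the same flask is then charged with CrCl2 and NiCl2: zerovalent nickel inserts into the C4a–I bond, transmetalation gives an aryl species of trivalent chromium, and this adds to the aldehyde (intramolecular Nozaki–Hiyama–Kishi reaction), closing the six-membered carbocycle of ring A in a 6-exo-trig mode (bond C4a–C4). C3 (R) is set by the catalyst: the enamine double bond lies away from the tert-butyl group and the 5-methyl group shields one face, so the radical enters from the other. C4 (S, hydroxyl cis to the aryl group) is set by the C3 center and the substrate: in the chair-like closure the aryl group is pseudo-equatorial and anti to the attacking C4a (Felkin–Anh), and the bulky, non-chelating OTIPS group on C5 keeps the forming C4–O bond out of the arene plane (pseudo-axial). The step needs closure at C4a and not at C8, addition to the aldehyde and not to the two ketones, and radical attack at C3 and not at C4; these are secured by the iodine placed between the acyl and silyloxy groups, by the aldehyde selectivity of organochromium reagents, and by the polarity of the enamine.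

Step 17
Reactants: 26 (3R,4S)-3-[(5R)-1,5-bis(tert-butyldimethylsilyloxy)-3-methyl-8-oxo-5,6,7,8-tetrahydronaphthalen-2-yl]-4-hydroxy-7-methyl-5-(triisopropylsilyloxy)-3,4-dihydronaphthalen-1(2H)-one
Product: 27 (3R,4S)-3-[(5R)-1,5-dihydroxy-3-methyl-8-oxo-5,6,7,8-tetrahydronaphthalen-2-yl]-4,5-dihydroxy-7-methyl-3,4-dihydronaphthalen-1(2H)-one
Conditions: TBAF, AcOH, THF, 0 °C to rt
Reagents that add atoms: none
Why: Fluoride should cleave the two aryl silyl ethers and the secondary silyl ether; acetic acid buffering avoids base-induced reactions of the hydroxy ketones, and no stereocenter is touched.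

**Compound list**

1 | 3-methoxy-5-methylbenzoic acid | COc1cc(C)cc(c1)C(=O)O | starting material
2 | lithium 2-lithio-3-methoxy-5-methylbenzoate | [Li]c1c(OC)cc(C)cc1C(=O)O[Li] | intermediate
3 | 2-iodo-3-methoxy-5-methylbenzoic acid | COc1cc(C)cc(C(=O)O)c1I | intermediate
4 | 2-iodo-N,3-dimethoxy-N,5-dimethylbenzamide | COc1cc(C)cc(C(=O)N(C)OC)c1I | intermediate
5 | 1-(2-iodo-3-methoxy-5-methylphenyl)ethan-1-one | COc1cc(C)cc(C(C)=O)c1I | intermediate
6 | 1-(3-hydroxy-2-iodo-5-methylphenyl)ethan-1-one | CC(=O)c1cc(C)cc(O)c1I | intermediate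
7 | 1-[2-iodo-5-methyl-3-(triisopropylsilyloxy)phenyl]ethan-1-one | CC(=O)c1cc(C)cc(O[Si](C(C)C)(C(C)C)C(C)C)c1I | intermediate
8 | 2-bromo-1-[2-iodo-5-methyl-3-(triisopropylsilyloxy)phenyl]ethan-1-one | BrCC(=O)c1cc(C)cc(O[Si](C(C)C)(C(C)C)C(C)C)c1I | intermediate
9 | 1,4-dioxaspiro[4.5]dec-6-en-8-one | O=C1C=CC2(CC1)OCCO2 | starting material
10 | (8R)-1,4-dioxaspiro[4.5]dec-6-en-8-ol | O[C@H]1C=CC2(CC1)OCCO2 | intermediate
11 | (8R)-8-(tert-butyldimethylsilyloxy)-1,4-dioxaspiro[4.5]dec-6-ene | CC(C)(C)[Si](C)(C)O[C@H]1C=CC2(CC1)OCCO2 | intermediate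
12 | (4R)-4-(tert-butyldimethylsilyloxy)cyclohex-2-en-1-one | CC(C)(C)[Si](C)(C)O[C@H]1C=CC(=O)CC1 | intermediate
13 | (4R)-2,3-dibromo-4-(tert-butyldimethylsilyloxy)cyclohexan-1-one (2,3-trans; mixture at C2 and C3) | CC(C)(C)[Si](C)(C)O[C@H]1C(Br)C(Br)C(=O)CC1 | intermediate
14 | (4R)-2-bromo-4-(tert-butyldimethylsilyloxy)cyclohex-2-en-1-one | CC(C)(C)[Si](C)(C)O[C@H]1C=C(Br)C(=O)CC1 | intermediate
15 | methyl 3-methylbut-2-enoate | COC(=O)C=C(C)C | starting material
16 | lithium 1-methoxy-3-methylbuta-1,3-dien-1-olate | [Li]OC(OC)=CC(C)=C | intermediate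
17 | methyl 2-(prop-1-en-2-yl)pent-4-enoate (racemic) | COC(=O)C(CC=C)C(C)=C | intermediate
18 | lithium 1-methoxy-2-(prop-1-en-2-yl)penta-1,4-dien-1-olate | [Li]OC(OC)=C(CC=C)C(C)=C | intermediate
19 | [1-methoxy-2-(prop-1-en-2-yl)penta-1,4-dien-1-yl]oxy-trimethylsilane (E/Z mixture) | COC(O[Si](C)(C)C)=C(CC=C)C(C)=C | intermediate
20 | (4R)-8a-bromo-4-(tert-butyldimethylsilyloxy)-8-methoxy-6-methyl-7-(prop-2-en-1-yl)-8-(trimethylsilyloxy)-3,4,4a,5,8,8a-hexahydronaphthalen-1(2H)-one (mixture at C4a, C8 and C8a) | C=CCC1=C(C)CC2[C@H](O[Si](C)(C)C(C)(C)C)CCC(=O)C2(Br)C1(OC)O[Si](C)(C)C | intermediate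
21 | (4R)-4-(tert-butyldimethylsilyloxy)-8-hydroxy-6-methyl-7-(prop-2-en-1-yl)-3,4-dihydronaphthalen-1(2H)-one | C=CCc1c(C)cc2c(c1O)C(=O)CC[C@H]2O[Si](C)(C)C(C)(C)C | intermediate
22 | (4R)-4,8-bis(tert-butyldimethylsilyloxy)-6-methyl-7-(prop-2-en-1-yl)-3,4-dihydronaphthalen-1(2H)-one | C=CCc1c(C)cc2c(c1O[Si](C)(C)C(C)(C)C)C(=O)CC[C@H]2O[Si](C)(C)C(C)(C)C | intermediate
23 | (4R)-4,8-bis(tert-butyldimethylsilyloxy)-6-methyl-7-(1,2,4-trioxolan-3-ylmethyl)-3,4-dihydronaphthalen-1(2H)-one (mixture at the trioxolane carbon) | C1(Cc2c(C)cc3c(c2O[Si](C)(C)C(C)(C)C)C(=O)CC[C@H]3O[Si](C)(C)C(C)(C)C)OCOO1 | intermediate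
24 | 2-[(5R)-1,5-bis(tert-butyldimethylsilyloxy)-3-methyl-8-oxo-5,6,7,8-tetrahydronaphthalen-2-yl]acetaldehyde | O=CCc1c(C)cc2c(c1O[Si](C)(C)C(C)(C)C)C(=O)CC[C@H]2O[Si](C)(C)C(C)(C)C | intermediate
25 | (2R)-2-[(5R)-1,5-bis(tert-butyldimethylsilyloxy)-3-methyl-8-oxo-5,6,7,8-tetrahydronaphthalen-2-yl]-4-[2-iodo-5-methyl-3-(triisopropylsilyloxy)phenyl]-4-oxobutanal | Cc1cc(O[Si](C(C)C)(C(C)C)C(C)C)c(I)c(c1)C(=O)C[C@H](c1c(C)cc2c(c1O[Si](C)(C)C(C)(C)C)C(=O)CC[C@H]2O[Si](C)(C)C(C)(C)C)C=O | intermediate
26 | (3R,4S)-3-[(5R)-1,5-bis(tert-butyldimethylsilyloxy)-3-methyl-8-oxo-5,6,7,8-tetrahydronaphthalen-2-yl]-4-hydroxy-7-methyl-5-(triisopropylsilyloxy)-3,4-dihydronaphthalen-1(2H)-one | Cc1cc(O[Si](C(C)C)(C(C)C)C(C)C)c2c(c1)C(=O)C[C@H](c1c(C)cc3c(c1O[Si](C)(C)C(C)(C)C)C(=O)CC[C@H]3O[Si](C)(C)C(C)(C)C)[C@@H]2O | intermediate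
27 | (3R,4S)-3-[(5R)-1,5-dihydroxy-3-methyl-8-oxo-5,6,7,8-tetrahydronaphthalen-2-yl]-4,5-dihydroxy-7-methyl-3,4-dihydronaphthalen-1(2H)-one | Cc1cc(O)c2c(c1)C(=O)C[C@H](c1c(C)cc3c(c1O)C(=O)CC[C@H]3O)[C@@H]2O | target

**Summary**

Total step count: 17.
Longest linear sequence: 9 steps (9 to 27 through steps 7, 8, 9, 10, 13, 14, 15, 16, 17).

**Steps most likely to fail**

1. Step 16 (key step). What may go wrong: the α-aryl aldehyde 25 enolizes in the amine-buffered medium before the chromium stage, so the configuration at C3 erodes; and alkylation of the hindered enamine is slow, so that reduction of 8 back to 7 competes. Fallback (sets out from 22 and 7, comes back at 25): the allyl group of 22 is isomerized with RuHCl(CO)(PPh3)3 to the E-propenyl arene F1, ozonolysis gives the aryl aldehyde F2, and a Henry condensation with nitromethane gives the nitroalkene F3. A Michael addition of ketone 7 catalysed by a trans-cyclohexane-1,2-diamine-derived primary amine–thiourea (enantiomer chosen for R at C3) gives the γ-nitro ketone F4, whose C3 center cannot enolize and which can be purified. Its potassium nitronate is oxidized with dimethyldioxirane (Nef reaction) to release 25 under neutral conditions, and the CrCl2/NiCl2 ring closure of step 16 is run at once to give 26.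

2. Step 13. What may go wrong: ring closure at the fully substituted ketene acetal carbon of 19 is slow, so the diene is lost by hydrolysis or the reaction stops after the first C–C bond. Fallback (sets out from 14 and 16, comes back at 21): dienolate 16 is silylated directly with TMSCl to the less hindered unsubstituted diene F5. Its Diels–Alder reaction with 14 gives the cycloadduct F6, which is aromatized as in step 13 to the phenol F7. O-Allylation (allyl bromide, K2CO3) gives the allyl ether F8, and an aromatic Claisen rearrangement, for which only one ortho position is free, gives 21.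

3. Step 6. What may go wrong: HBr released during the CuBr2 bromination cleaves the aryl silyl ether, after which the freed phenol ring is brominated, or a second bromine enters at the α-carbon. Fallback (sets out from 7, comes back at 8): LiHMDS and TMSCl convert 7 into the trimethylsilyl enol ether F9, which is brominated with N-bromosuccinimide under neutral conditions to give 8.

**Further compounds**

F1 | step 16 | (4R)-4,8-bis(tert-butyldimethylsilyloxy)-6-methyl-7-[(E)-prop-1-en-1-yl]-3,4-dihydronaphthalen-1(2H)-one | C/C=C/c1c(C)cc2c(c1O[Si](C)(C)C(C)(C)C)C(=O)CC[C@H]2O[Si](C)(C)C(C)(C)C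
F2 | step 16 | (5R)-1,5-bis(tert-butyldimethylsilyloxy)-3-methyl-8-oxo-5,6,7,8-tetrahydronaphthalene-2-carbaldehyde | O=Cc1c(C)cc2c(c1O[Si](C)(C)C(C)(C)C)C(=O)CC[C@H]2O[Si](C)(C)C(C)(C)C
F3 | step 16 | (4R)-4,8-bis(tert-butyldimethylsilyloxy)-6-methyl-7-[(E)-2-nitroethenyl]-3,4-dihydronaphthalen-1(2H)-one | [O-][N+](=O)/C=C/c1c(C)cc2c(c1O[Si](C)(C)C(C)(C)C)C(=O)CC[C@H]2O[Si](C)(C)C(C)(C)C
F4 | step 16 | (3R)-3-[(5R)-1,5-bis(tert-butyldimethylsilyloxy)-3-methyl-8-oxo-5,6,7,8-tetrahydronaphthalen-2-yl]-1-[2-iodo-5-methyl-3-(triisopropylsilyloxy)phenyl]-4-nitrobutan-1-one | Cc1cc(O[Si](C(C)C)(C(C)C)C(C)C)c(I)c(c1)C(=O)C[C@H](c1c(C)cc2c(c1O[Si](C)(C)C(C)(C)C)C(=O)CC[C@H]2O[Si](C)(C)C(C)(C)C)C[N+](=O)[O-]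
F5 | step 13 | (1-methoxy-3-methylbuta-1,3-dien-1-yl)oxy-trimethylsilane | COC(O[Si](C)(C)C)=CC(C)=C
F6 | step 13 | (4R)-8a-bromo-4-(tert-butyldimethylsilyloxy)-8-methoxy-6-methyl-8-(trimethylsilyloxy)-3,4,4a,5,8,8a-hexahydronaphthalen-1(2H)-one (mixture at C4a, C8 and C8a) | C1=C(C)CC2[C@H](O[Si](C)(C)C(C)(C)C)CCC(=O)C2(Br)C1(OC)O[Si](C)(C)C
F7 | step 13 | (4R)-4-(tert-butyldimethylsilyloxy)-8-hydroxy-6-methyl-3,4-dihydronaphthalen-1(2H)-one | Cc1cc2c(c(O)c1)C(=O)CC[C@H]2O[Si](C)(C)C(C)(C)C
F8 | step 13 | (4R)-4-(tert-butyldimethylsilyloxy)-6-methyl-8-(prop-2-en-1-yloxy)-3,4-dihydronaphthalen-1(2H)-one | C=CCOc1cc(C)cc2c1C(=O)CC[C@H]2O[Si](C)(C)C(C)(C)C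
F9 | step 6 | {1-[2-iodo-5-methyl-3-(triisopropylsilyloxy)phenyl]ethenyl}oxy-trimethylsilane | C=C(O[Si](C)(C)C)c1cc(C)cc(O[Si](C(C)C)(C(C)C)C(C)C)c1I
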